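Read the stall as a rate.

| setting | spring | summer | flask |
|---|---|---|---|
| starting material | 0.022 M | 0.022 M | 0.022 M |
| partner | 2 equiv | 2 equiv | 2.00 equiv |
| second substrate | 0.50 equiv | 0.50 equiv | 0.500 equiv |
| third substrate | 2 equiv | 2 equiv | 2.00 equiv |
| protic impurity | 0.011 M | 0.011 M | 0.0110 M |
| temperature | 25 °C | 20 °C | 25 °C |
| remark | the very flask that is asked about, followed so far | run made earlier |  |
| time |  |  | 8.0 d |

- spring (time / d: target / %, starting material / %): 1.25: 39.4, 59.2; 2.50: 45.4, 55.9; 3.00: 43.8, 54.8; 5.00: 46.9, 54.3; 6.00: 42.3, 54.2; 8.00: 44.2, 53.3
- summer (time / d: target / %, starting material / %): 1.25: 35.9, 64.4; 2.50: 43.7, 58.0; 3.00: 43.7, 58.3; 5.00: 44.4, 56.2; 6.00: 48.0, 55.9; 8.00: 46.9, 52.4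

(readings scatter by 1 percentage point)

- beta: change nothing and wait 4.0 d more
- eta: at 8.0 d raise the temperature by 15 K, then wait 4.0 d
- theta: at 8.0 d add starting material, 50.0% of the amount charged, then wait 4.0 d
- delta: at 8.0 d add partner, 50.0% of the amount charged, then wait 4.0 d

- the volume of additions can be left aside
- what was read earlier has a scatter of 1 percentage point, one standard deviation
- a reading or a percentage of target counts all its forms, free or not

- target, in percent of the starting material first charged, at 8.0 d
- the remedy with the largest gain of target, or "none" below 2 percentage points (beta / eta / theta / delta / none)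
- target present, in percent of the starting material first charged, after beta
- target present, in percent of the starting material first charged, after delta

Take the spring run, which is this flask, and count in half-lives. Over the first 1.25 d, starting material falls by 0.326 d⁻¹. Read as first-order loss, that gives h, the half-life of starting material over that first stretch of the run:

h = 1.65 d

From 2.50 d to 8.00 d the fall is 0.00473 d⁻¹, so the rate has dropped 68.9-fold. The decline of starting material itself gives a factor of 1.46. The remaining factor, 47.4, is more than that, so put it on another reactant. Take this to be the partner, the limiting reagent, though no reading shows it. The late half-life is a rough reading, given the scatter: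

h(late) = 80.0 d

Now count the half-lives each remedy offers in 4.0 d. Adding starting material leaves the half-life as it is, so it counts like waiting. For heat, scale by the summer run's start, 1.97 d, for each 5 K step. Added partner restores half its first charge, so the half-life becomes twice h.

wait, or add starting material: 0.0500
heat: 0.0845
add partner: 1.21

Choose delta, since its count is the largest. The late readings put target near 46.1% now. Waiting adds about 1.8 percentage points at the late pace. With that longer half-life held through the 4.0 d, this count puts target after delta at 77.0%.

The forecast gives 45.5% now, 46.4% after waiting, 46.8% after delta, and best none, saying of more partner that “it cannot lift the ceiling”. This differs from the reckoning above on delta.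

The flask gives 45.9% now, 45.9% after beta, 82.5% after delta, and best delta, with a gain of 37 points.

    third substrate → decomposition product (k = 2.13 × 10⁻⁸ s⁻¹, Ea = 107 kJ mol⁻¹)
    third substrate + protic impurity → quenched substrate (k = 0.00120 M⁻¹ s⁻¹, Ea = 73.0 kJ mol⁻¹)
    third substrate + partner → third product (k = 6.79 × 10⁻⁴ M⁻¹ s⁻¹, Ea = 61.0 kJ mol⁻¹)
    starting material + partner → target (k = 3.88 × 10⁻⁴ M⁻¹ s⁻¹, Ea = 56.0 kJ mol⁻¹)
    partner + target ⇌ idle adduct, settled at all times (K = 10.3 M⁻¹, ΔH = −90.0 kJ mol⁻¹)
    second substrate + partner → second product (k = 0.00153 M⁻¹ s⁻¹, Ea = 52.0 kJ mol⁻¹)
    (constants at 25 °C)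

In the flask, the step of starting material with partner had a half-life of 0.96 d at 0.194 d, but with free partner at 0.0095% of its charge at 8.00 d the same step reckons to 4930 d, which is 2988 times h. The same count on the neighbour with 0.120 equiv of second substrate, where free partner stands at 0.25%, gives 188 d, or 114 times h, and that flask holds 60.1% of target at 8.00 d.

The runs are calculated on assumed constants, noise included.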